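**Retrosynthetic overview**

1. Carbons are numbered C1 (the alkyne CH) through C15 (the ethyl CH3); the oxolane holding C4–C7 is ring A and the one holding C9–C12 is ring B. The plan rests on ring B, where C10–Br is cis to the C8 methylene on C9 and sits beside an anti C12–O/C13–Br pair.
2. Late bonds: C3–Br by SN2 on the (3R)-propargylic alcohol (chelation-controlled ethynylation of the C3 aldehyde); C10–Br by SN2 on the C10 alcohol, which comes from a C10–SiMe2Ph group by Tamao–Fleming oxidation.
3. Key disconnection: ring B is cut at C11–C12 and O–C9 (silyl-shift [3+2] annulation) into the ring A allylsilane (silicon on C9, 9R, alkene C10=C11) and (R)-2-bromobutanal, which carries C13–Br in.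
4. The allylsilane comes from the E-allylic phosphate (C9=C10, C11–OP) by enantioselective copper-catalysed SN2′ silylation; ring A is made first, from L-arabinose (3-deoxy-L-threo-pentonolactone, then all-cis C-allylation at C7).
5. Ring order: ring A (chiral pool), then ring B (key step); the aldehyde comes from (R)-2-aminobutanoic acid through the bromohydrin.

Key step: step 16

Assumption: in step 11 the chiral carbene–copper catalyst, not the remote C7 centre, decides C9; its sense of induction is fixed once on a model phosphate and the ligand enantiomer that gives 9R is used.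

Choices made for the annulation precursor:
- The C3 oxygen carries a triisopropylsilyl group, so the only aryl–silicon bond in the annulation product is the one to be oxidised.
- The C6 acetate is put on only after the methoxide-mediated silylation.
- The aldehyde is made amine-free from its bromohydrin just before use.

**Route**

Step 1
Reactants: 1 L-arabinose
Product: 3 L-arabinono-1,4-lactone [(3R,4R,5S)-3,4-dihydroxy-5-(hydroxymethyl)oxolan-2-one], via L-arabinonic acid 2 (not isolated)
Conditions: Br2, NaHCO3, H2O, 0 °C to rt; concentrate, extract into EtOH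
Reagents that add atoms: none
Why: Bromine-water oxidation of the aldose hemiacetal to the aldonic acid, which closes to the γ-lactone on concentration; no stereocentre is touched and C4 of the sugar becomes C4 of the target.

Step 2
Reactants: 3 L-arabinono-1,4-lactone
Product: 4 2,3,5-tri-O-acetyl-L-arabinono-1,4-lactone
Conditions: Ac2O, pyridine, 0 °C to rt
Reagents that add atoms: acetic anhydride, CC(=O)OC(C)=O
Why: Pyridine-promoted O-acetylation of all three hydroxyls, which puts a leaving group β to the lactone carbonyl for the next step.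

Step 3
Reactants: 4 2,3,5-tri-O-acetyl-L-arabinono-1,4-lactone
Product: 6 2,5-di-O-acetyl-3-deoxy-L-threo-pentono-1,4-lactone [(3R,5R)-3-acetoxy-5-(acetoxymethyl)oxolan-2-one], via acetoxybutenolide 5 (not isolated)
Conditions: Et3N, H2 (1 atm), 10% Pd/C, EtOAc, rt
Reagents that add atoms: none
Why: E1cB loss of the acetate β to the lactone carbonyl gives the 2-acetoxybutenolide, and heterogeneous hydrogenation should deliver H2 to the face away from the acetoxymethyl group, which sets C6 (R) cis to the C4 side chain and leaves C5 as CH2.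

Step 4
Reactants: 6 2,5-di-O-acetyl-3-deoxy-L-threo-pentono-1,4-lactone
Product: 7 3-deoxy-L-threo-pentono-1,4-lactone [(3R,5R)-3-hydroxy-5-(hydroxymethyl)oxolan-2-one]
Conditions: AcCl (cat.), MeOH, rt; concentrate
Reagents that add atoms: none
Why: Acid-catalysed transesterification with methanol removes both acetates, the γ-lactone re-forms on concentration and the acidic medium does not epimerise C6.

Step 5
Reactants: 7 3-deoxy-L-threo-pentono-1,4-lactone
Product: 9 (3R,5R)-3-(triethylsilyloxy)-5-[(triisopropylsilyloxy)methyl]oxolan-2-one, via primary triisopropylsilyl ether 8 (not isolated)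
Conditions: TIPSCl, imidazole, DMF, 0 °C; then TESCl, rt
Reagents that add atoms: chlorotriisopropylsilane, CC(C)[Si](Cl)(C(C)C)C(C)C; chlorotriethylsilane, CC[Si](Cl)(CC)CC
Why: Stepwise silylation, in which the bulky chloride should take only the primary C3 hydroxyl and the smaller one then caps the C6 hydroxyl, so that C6 can later be freed alone by mild acid.

Step 6
Reactants: 9 bis-silyl lactone
Product: 11 (3R,5R)-3-(triethylsilyloxy)-5-[(triisopropylsilyloxy)methyl]oxolan-2-yl acetate (both anomers), via aluminium lactolate 10 (not isolated)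
Conditions: i-Bu2AlH, CH2Cl2, −78 °C; then pyridine, DMAP, Ac2O, −78 to 0 °C
Reagents that add atoms: acetic anhydride, CC(=O)OC(C)=O
Why: Reductive acetylation: hydride addition to the lactone at −78 °C stops at the aluminium hemiacetal, which is acetylated in the flask before it can open to the hydroxy aldehyde.

Step 7
Reactants: 11 lactol acetate
Product: 12 (2R,3R,5R)-2-allyl-3-(triethylsilyloxy)-5-[(triisopropylsilyloxy)methyl]oxolane (all-cis)
Conditions: allyltrimethylsilane, BF3·OEt2, CH2Cl2, −78 °C
Reagents that add atoms: allyltrimethylsilane, C=CC[Si](C)(C)C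
Why: Hosomi–Sakurai C-glycosylation through the five-membered oxocarbenium ion, in which the envelope with the C6 silyloxy group and the C4 side chain both pseudo-equatorial should be attacked from inside, so that the allyl group ends cis to both and C7 is set as R.

Step 8
Reactants: 12 C-allyl oxolane
Product: 13 methyl (E)-4-[(2R,3R,5R)-3-(triethylsilyloxy)-5-[(triisopropylsilyloxy)methyl]oxolan-2-yl]but-2-enoate
Conditions: methyl acrylate, second-generation Hoveyda–Grubbs catalyst (5 mol %), CH2Cl2, 40 °C
Reagents that add atoms: methyl acrylate, C=CC(=O)OC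
Why: Olefin cross-metathesis of the terminal alkene with an electron-poor acrylate partner, which should give the cross product as the E enoate and brings in C10 and C11.

Step 9
Reactants: 13 E-enoate
Product: 14 (E)-4-[(2R,3R,5R)-3-(triethylsilyloxy)-5-[(triisopropylsilyloxy)methyl]oxolan-2-yl]but-2-en-1-ol
Conditions: i-Bu2AlH, CH2Cl2, −78 °C
Reagents that add atoms: none
Why: 1,2-Reduction of the conjugated ester with the aluminium hydride at low temperature gives the allylic alcohol without change of the alkene geometry or of the silyl ethers.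

Step 10
Reactants: 14 E-allylic alcohol
Product: 15 diethyl (E)-4-[(2R,3R,5R)-3-(triethylsilyloxy)-5-[(triisopropylsilyloxy)methyl]oxolan-2-yl]but-2-en-1-yl phosphate
Conditions: (EtO)2P(O)Cl, pyridine, DMAP (cat.), CH2Cl2, 0 °C
Reagents that add atoms: diethyl chlorophosphate, CCOP(=O)(Cl)OCC
Why: O-Phosphorylation of the primary allylic alcohol provides the leaving group for the copper-catalysed allylic substitution.

Step 11
Reactants: 15 E-allylic phosphate
Product: 16 (2R,3R,5R)-2-[(2R)-2-(dimethylphenylsilyl)but-3-en-1-yl]-3-(triethylsilyloxy)-5-[(triisopropylsilyloxy)methyl]oxolane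
Conditions: PhMe2Si–Bpin, CuCl (5 mol %), chiral imidazolinium salt (carbene precursor, 6 mol %), NaOMe, THF, 0 °C
Reagents that add atoms: (dimethylphenylsilyl)boronic acid pinacol ester, CC1(C)OB(OC1(C)C)[Si](C)(C)c1ccccc1
Why: Copper-catalysed γ-selective allylic substitution (SN2′) with a silyl nucleophile released from the Si–B reagent by methoxide, in which the chiral carbene ligand on copper should decide the face of C9 and so give the 9R silane with the terminal C10=C11 alkene.

Step 12
Reactants: 16 allylsilane with C6 triethylsilyl ether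
Product: 18 (2R,3R,5R)-2-[(2R)-2-(dimethylphenylsilyl)but-3-en-1-yl]-5-[(triisopropylsilyloxy)methyl]oxolan-3-yl acetate, via C6 alcohol 17 (not isolated)
Conditions: PPTS, MeOH, rt; concentrate; then Ac2O, pyridine, DMAP (cat.), CH2Cl2, rt
Reagents that add atoms: acetic anhydride, CC(=O)OC(C)=O
Why: Mild acid methanolysis should remove the secondary triethylsilyl ether but not the primary triisopropylsilyl ether or the allylsilane, and acetylation of the freed alcohol then installs the C6 acetate of the target.

Step 13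
Reactants: 19 (R)-2-aminobutanoic acid
Product: 20 (R)-2-bromobutanoic acid
Conditions: NaNO2, 48% HBr, KBr, H2O, −5 to 0 °C
Reagents that add atoms: hydrogen bromide, Br
Why: Diazotisation of the α-amino acid in the presence of bromide proceeds with net retention (α-lactone formation and opening, double inversion), so C13 keeps the R configuration of the amino acid.

Step 14
Reactants: 20 (R)-2-bromobutanoic acid
Product: 21 (R)-2-bromobutan-1-ol
Conditions: BH3·SMe2, THF, 0 °C to rt; MeOH
Reagents that add atoms: none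
Why: Borane reduces the carboxylic acid selectively to the primary alcohol without touching the C–Br bond, and the bromohydrin serves as the configurationally stable store of the aldehyde.

Step 15
Reactants: 21 (R)-2-bromobutan-1-ol
Product: 22 (R)-2-bromobutanal
Conditions: Dess–Martin periodinane, CH2Cl2, 0 °C; filter through silica (pentane/CH2Cl2), use the cold solution at once
Reagents that add atoms: none
Why: Dess–Martin oxidation under neutral and amine-free conditions should give the α-bromo aldehyde without enolisation, and the solution is used at once.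

Step 16
Reactants: 18 ring A allylsilane acetate; 22 (R)-2-bromobutanal
Product: 23 (2R,3R,5R)-2-{[(2S,3R,5S)-5-[(1R)-1-bromopropyl]-3-(dimethylphenylsilyl)oxolan-2-yl]methyl}-5-[(triisopropylsilyloxy)methyl]oxolan-3-yl acetate
Conditions: 22 (2 equiv), BF3·OEt2 (1.2 equiv), CH2Cl2, −78 to −30 °C; Et3N, then NaHCO3 (aq)
Reagents that add atoms: none
Why: BF3 activates 22, the alkene terminus C11 of 18 adds to the carbonyl carbon C12 on the face opposite the C9–Si bond (anti-SE2′), silicon bridges the resulting cation between C9 and C10, and the BF3-bound C12 alkoxide then opens the bridge at C9 from the back while silicon stays on C10; this is the Lewis-acid silyl-shift [3+2] annulation of α-chiral allylsilanes with aldehydes, here with an α-bromo aldehyde as an untested partner of a known reaction type. Ring B closes by five-membered attack on C9 of the silicon-bridged ion (endo with respect to the three-membered ring), which should win over four-membered closure at C10 to an oxetane. C9 (S) follows from the 9R silane by inversion, and C10 (R, silicon trans to C8) from the same centre, because the allylsilane reacts with C9–H eclipsing the alkene (allylic 1,3-strain) and silicon bridges on the face where it started. C12 (S) is set by the aldehyde: with the C=O and C13–Br dipoles opposed (Cornforth model) the nucleophile passes C13–H, which gives the anti C12–O/C13–Br pair, and this is also the face that the synclinal open transition state of the 9R silane prefers (2,5-cis ring), so the two controls reinforce each other. The step needs ring closure to outrun loss of silicon (plain allylation), which the monodentate BF3, the phenyldimethylsilyl group and low temperature should favour, and it needs 22 to keep its configuration, which the amine-free solution and −78 °C should secure.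

Step 17
Reactants: 23 annulation product
Product: 24 (2R,3R,5R)-2-{[(2S,3R,5S)-5-[(1R)-1-bromopropyl]-3-hydroxyoxolan-2-yl]methyl}-5-[(triisopropylsilyloxy)methyl]oxolan-3-yl acetate
Conditions: KBr, AcOOH, NaOAc, AcOH, 0 °C to rt
Reagents that add atoms: peracetic acid, CC(=O)OO
Why: Tamao–Fleming oxidation, in which bromodesilylation of the phenyl group is followed by peracid-induced 1,2-shift of C10 from silicon to oxygen with retention, so the C10 hydroxyl stays trans to C8 (10R); the C3 silyl ether has no aryl–silicon bond and is not attacked.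

Step 18
Reactants: 24 C10 alcohol
Product: 25 (2R,3R,5R)-2-{[(2S,3S,5S)-3-bromo-5-[(1R)-1-bromopropyl]oxolan-2-yl]methyl}-5-[(triisopropylsilyloxy)methyl]oxolan-3-yl acetate
Conditions: CBr4, P(n-C8H17)3, toluene, 70 °C
Reagents that add atoms: carbon tetrabromide, BrC(Br)(Br)Br
Why: Appel-type bromination via the alkoxyphosphonium bromide, in which bromide attacks C10 from the back (SN2) and so inverts it to the bromide cis to C8 (10S).

Step 19
Reactants: 25 C10 bromide
Product: 26 (2R,3R,5R)-2-{[(2S,3S,5S)-3-bromo-5-[(1R)-1-bromopropyl]oxolan-2-yl]methyl}-5-(hydroxymethyl)oxolan-3-yl acetate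
Conditions: HF·pyridine, pyridine, THF, 0 °C to rt
Reagents that add atoms: none
Why: Fluoride-mediated cleavage of the silyl ether under buffered acidic conditions frees the C3 hydroxyl without E2 loss of the secondary bromides and without cleavage or shift of the acetate.

Step 20
Reactants: 26 C3 alcohol
Product: 27 (2R,3R,5R)-2-{[(2S,3S,5S)-3-bromo-5-[(1R)-1-bromopropyl]oxolan-2-yl]methyl}-5-formyloxolan-3-yl acetate
Conditions: Dess–Martin periodinane, NaHCO3, CH2Cl2, 0 °C to rt
Reagents that add atoms: none
Why: Dess–Martin oxidation stops at the α-alkoxy aldehyde, which is taken on crude so that C4 does not epimerise.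

Step 21
Reactants: 27 C3 aldehyde
Product: 28 (2R,3R,5R)-2-{[(2S,3S,5S)-3-bromo-5-[(1R)-1-bromopropyl]oxolan-2-yl]methyl}-5-[(1R)-1-hydroxyprop-2-yn-1-yl]oxolan-3-yl acetate
Conditions: MgBr2·OEt2, CH2Cl2, −78 °C; then HC≡CMgBr (THF), −78 °C; NH4Cl (aq)
Reagents that add atoms: ethynylmagnesium bromide, C#C[Mg]Br
Why: Chelation-controlled Grignard addition (Cram chelate model), in which magnesium bridges the aldehyde oxygen and the ring A oxygen and the acetylide adds on the side of C4–H, which should give the 3R alcohol (syn to the ring oxygen); at −78 °C the aldehyde should react far faster than the acetate.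

Step 22
Reactants: 28 (3R)-propargylic alcohol
Product: 29 (2R,3R,5R)-2-{[(2S,3S,5S)-3-bromo-5-[(1R)-1-bromopropyl]oxolan-2-yl]methyl}-5-[(1S)-1-bromoprop-2-yn-1-yl]oxolan-3-yl acetate (target)
Conditions: CBr4, PPh3, CH2Cl2, −20 to 0 °C
Reagents that add atoms: carbon tetrabromide, BrC(Br)(Br)Br
Why: Appel reaction, in which bromide displaces the propargylic alkoxyphosphonium group by SN2 with inversion to give the 3S bromide, low temperature holding back SN2′ attack and bromide exchange.

**Compound list**

1 | L-arabinose (open-chain form) | O=C[C@H](O)[C@@H](O)[C@@H](O)CO | starting material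
2 | L-arabinonic acid | OC(=O)[C@H](O)[C@@H](O)[C@@H](O)CO | intermediate
3 | L-arabinono-1,4-lactone, (3R,4R,5S)-3,4-dihydroxy-5-(hydroxymethyl)oxolan-2-one | O=C1[C@H](O)[C@@H](O)[C@H](CO)O1 | intermediate
4 | 2,3,5-tri-O-acetyl-L-arabinono-1,4-lactone | O=C1[C@H](OC(C)=O)[C@@H](OC(C)=O)[C@H](COC(C)=O)O1 | intermediate
5 | (5R)-3-acetoxy-5-(acetoxymethyl)furan-2(5H)-one | CC(=O)OC[C@H]1C=C(OC(C)=O)C(=O)O1 | intermediate
6 | (3R,5R)-3-acetoxy-5-(acetoxymethyl)oxolan-2-one (2,5-di-O-acetyl-3-deoxy-L-threo-pentono-1,4-lactone) | CC(=O)OC[C@H]1C[C@@H](OC(C)=O)C(=O)O1 | intermediate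
7 | (3R,5R)-3-hydroxy-5-(hydroxymethyl)oxolan-2-one | OC[C@H]1C[C@@H](O)C(=O)O1 | intermediate
8 | (3R,5R)-3-hydroxy-5-[(triisopropylsilyloxy)methyl]oxolan-2-one | CC(C)[Si](C(C)C)(C(C)C)OC[C@H]1C[C@@H](O)C(=O)O1 | intermediate
9 | (3R,5R)-3-(triethylsilyloxy)-5-[(triisopropylsilyloxy)methyl]oxolan-2-one | CC(C)[Si](C(C)C)(C(C)C)OC[C@H]1C[C@@H](O[Si](CC)(CC)CC)C(=O)O1 | intermediate
10 | diisobutylaluminium (3R,5R)-3-(triethylsilyloxy)-5-[(triisopropylsilyloxy)methyl]oxolan-2-olate (both C2 epimers) | CC(C)[Si](C(C)C)(C(C)C)OC[C@H]1C[C@@H](O[Si](CC)(CC)CC)C(O[Al](CC(C)C)CC(C)C)O1 | intermediate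
11 | (3R,5R)-3-(triethylsilyloxy)-5-[(triisopropylsilyloxy)methyl]oxolan-2-yl acetate (both anomers) | CC(C)[Si](C(C)C)(C(C)C)OC[C@H]1C[C@@H](O[Si](CC)(CC)CC)C(OC(C)=O)O1 | intermediate
12 | (2R,3R,5R)-2-allyl-3-(triethylsilyloxy)-5-[(triisopropylsilyloxy)methyl]oxolane | CC(C)[Si](C(C)C)(C(C)C)OC[C@H]1C[C@@H](O[Si](CC)(CC)CC)[C@@H](CC=C)O1 | intermediate
13 | methyl (E)-4-[(2R,3R,5R)-3-(triethylsilyloxy)-5-[(triisopropylsilyloxy)methyl]oxolan-2-yl]but-2-enoate | CC(C)[Si](C(C)C)(C(C)C)OC[C@H]1C[C@@H](O[Si](CC)(CC)CC)[C@@H](C/C=C/C(=O)OC)O1 | intermediate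
14 | (E)-4-[(2R,3R,5R)-3-(triethylsilyloxy)-5-[(triisopropylsilyloxy)methyl]oxolan-2-yl]but-2-en-1-ol | CC(C)[Si](C(C)C)(C(C)C)OC[C@H]1C[C@@H](O[Si](CC)(CC)CC)[C@@H](C/C=C/CO)O1 | intermediate
15 | diethyl (E)-4-[(2R,3R,5R)-3-(triethylsilyloxy)-5-[(triisopropylsilyloxy)methyl]oxolan-2-yl]but-2-en-1-yl phosphate | CC(C)[Si](C(C)C)(C(C)C)OC[C@H]1C[C@@H](O[Si](CC)(CC)CC)[C@@H](C/C=C/COP(=O)(OCC)OCC)O1 | intermediate
16 | (2R,3R,5R)-2-[(2R)-2-(dimethylphenylsilyl)but-3-en-1-yl]-3-(triethylsilyloxy)-5-[(triisopropylsilyloxy)methyl]oxolane | CC(C)[Si](C(C)C)(C(C)C)OC[C@H]1C[C@@H](O[Si](CC)(CC)CC)[C@@H](C[C@@H]([Si](C)(C)c2ccccc2)C=C)O1 | intermediate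
17 | (2R,3R,5R)-2-[(2R)-2-(dimethylphenylsilyl)but-3-en-1-yl]-5-[(triisopropylsilyloxy)methyl]oxolan-3-ol | CC(C)[Si](C(C)C)(C(C)C)OC[C@H]1C[C@@H](O)[C@@H](C[C@@H]([Si](C)(C)c2ccccc2)C=C)O1 | intermediate
18 | (2R,3R,5R)-2-[(2R)-2-(dimethylphenylsilyl)but-3-en-1-yl]-5-[(triisopropylsilyloxy)methyl]oxolan-3-yl acetate | CC(C)[Si](C(C)C)(C(C)C)OC[C@H]1C[C@@H](OC(C)=O)[C@@H](C[C@@H]([Si](C)(C)c2ccccc2)C=C)O1 | intermediate
19 | (R)-2-aminobutanoic acid | CC[C@@H](N)C(=O)O | starting material
20 | (R)-2-bromobutanoic acid | CC[C@@H](Br)C(=O)O | intermediate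
21 | (R)-2-bromobutan-1-ol | CC[C@@H](Br)CO | intermediate
22 | (R)-2-bromobutanal | CC[C@@H](Br)C=O | intermediate
23 | (2R,3R,5R)-2-{[(2S,3R,5S)-5-[(1R)-1-bromopropyl]-3-(dimethylphenylsilyl)oxolan-2-yl]methyl}-5-[(triisopropylsilyloxy)methyl]oxolan-3-yl acetate | CC(C)[Si](C(C)C)(C(C)C)OC[C@H]1C[C@@H](OC(C)=O)[C@@H](C[C@@H]2O[C@H]([C@H](Br)CC)C[C@H]2[Si](C)(C)c2ccccc2)O1 | intermediate
24 | (2R,3R,5R)-2-{[(2S,3R,5S)-5-[(1R)-1-bromopropyl]-3-hydroxyoxolan-2-yl]methyl}-5-[(triisopropylsilyloxy)methyl]oxolan-3-yl acetate | CC(C)[Si](C(C)C)(C(C)C)OC[C@H]1C[C@@H](OC(C)=O)[C@@H](C[C@@H]2O[C@H]([C@H](Br)CC)C[C@H]2O)O1 | intermediate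
25 | (2R,3R,5R)-2-{[(2S,3S,5S)-3-bromo-5-[(1R)-1-bromopropyl]oxolan-2-yl]methyl}-5-[(triisopropylsilyloxy)methyl]oxolan-3-yl acetate | CC(C)[Si](C(C)C)(C(C)C)OC[C@H]1C[C@@H](OC(C)=O)[C@@H](C[C@@H]2O[C@H]([C@H](Br)CC)C[C@@H]2Br)O1 | intermediate
26 | (2R,3R,5R)-2-{[(2S,3S,5S)-3-bromo-5-[(1R)-1-bromopropyl]oxolan-2-yl]methyl}-5-(hydroxymethyl)oxolan-3-yl acetate | OC[C@H]1C[C@@H](OC(C)=O)[C@@H](C[C@@H]2O[C@H]([C@H](Br)CC)C[C@@H]2Br)O1 | intermediate
27 | (2R,3R,5R)-2-{[(2S,3S,5S)-3-bromo-5-[(1R)-1-bromopropyl]oxolan-2-yl]methyl}-5-formyloxolan-3-yl acetate | O=C[C@H]1C[C@@H](OC(C)=O)[C@@H](C[C@@H]2O[C@H]([C@H](Br)CC)C[C@@H]2Br)O1 | intermediate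
28 | (2R,3R,5R)-2-{[(2S,3S,5S)-3-bromo-5-[(1R)-1-bromopropyl]oxolan-2-yl]methyl}-5-[(1R)-1-hydroxyprop-2-yn-1-yl]oxolan-3-yl acetate | C#C[C@@H](O)[C@H]1C[C@@H](OC(C)=O)[C@@H](C[C@@H]2O[C@H]([C@H](Br)CC)C[C@@H]2Br)O1 | intermediate
29 | (2R,3R,5R)-2-{[(2S,3S,5S)-3-bromo-5-[(1R)-1-bromopropyl]oxolan-2-yl]methyl}-5-[(1S)-1-bromoprop-2-yn-1-yl]oxolan-3-yl acetate | C#C[C@H](Br)[C@H]1C[C@@H](OC(C)=O)[C@@H](C[C@@H]2O[C@H]([C@H](Br)CC)C[C@@H]2Br)O1 | target

**Step count**

Total step count: 22. Longest linear sequence: 19 steps (steps 1–12, then 16–22); steps 13–15 form the short aldehyde branch.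

**Three steps most likely to fail**

1. Step 16 (key step). After the C11–C12 bond has formed, the silicon-bridged cation may lose silicon (plain allylation) faster than the C12 oxygen closes on C9, and facial control at C12 may erode if the aldehyde enolises. The fallback sets out from 18 and 22 and comes back at 24. The allylation is run on purpose as a Hosomi–Sakurai reaction (TiCl4, CH2Cl2, −78 °C), which keeps the Cornforth control at C12 and should give the E-homoallylic bromohydrin F1. Its hydroxyl is capped as the triethylsilyl ether F2 (TESOTf, 2,6-lutidine), so that base cannot close the bromohydrin to an epoxide. Shi epoxidation (D-fructose-derived ketone, KHSO5, K2CO3 buffer, 0 °C), which gives R,R epoxides from E-dialkyl alkenes, should give the 9R,10R epoxide F3. CSA in CH2Cl2/MeOH then removes the silyl group, and the C12 hydroxyl opens the epoxide at C9 with inversion (five-membered closure instead of oxetane). This gives alcohol 24 and makes step 17 unnecessary.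

2. Step 18. Bromide has to enter at C10 on the face that carries C8 and C13, so E2 elimination to the dihydrofuran and participation of the ring A oxygen (five-membered oxonium ion, then retention or ring opening) may outrun direct substitution. The fallback sets out from 24 and comes back at 25. Activation and substitution are separated: 24 is converted into the isolated C10 chloromethanesulfonate F4 (ClCH2SO2Cl, 2,6-lutidine, CH2Cl2, 0 °C), and this is displaced with n-Bu4NBr in toluene at room temperature, where a large excess of soluble bromide and the low temperature should favour bimolecular inversion.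

3. Step 21. Facial selectivity may be poor if the non-chelated (polar Felkin–Anh) pathway competes, and the Grignard reagent may attack the acetate. The fallback sets out from 27 and comes back at 28; C3 is set by a reagent instead. Lithium (trimethylsilyl)acetylide is added at −78 °C without regard to selectivity to give the silylated propargylic alcohols F5 (both C3 epimers), and Dess–Martin oxidation gives the ynone F6. Noyori transfer hydrogenation (RuCl[(S,S)-TsDPEN](p-cymene), i-PrOH), with the alkynyl group in the place of the aryl group of the standard model, should give the silylated 3R alcohol F7. TBAF buffered with AcOH (THF, 0 °C) then removes the alkynyl silyl group to give 28.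

**Further compounds**

F1 | step 16 | (2R,3R,5R)-2-[(2E,5S,6R)-6-bromo-5-hydroxyoct-2-en-1-yl]-5-[(triisopropylsilyloxy)methyl]oxolan-3-yl acetate | CC(C)[Si](C(C)C)(C(C)C)OC[C@H]1C[C@@H](OC(C)=O)[C@@H](C/C=C/C[C@H](O)[C@H](Br)CC)O1
F2 | step 16 | triethylsilyl ether of F1 at the C12 oxygen | CC(C)[Si](C(C)C)(C(C)C)OC[C@H]1C[C@@H](OC(C)=O)[C@@H](C/C=C/C[C@H](O[Si](CC)(CC)CC)[C@H](Br)CC)O1
F3 | step 16 | (9R,10R)-epoxide of F2 (trans-oxirane between C9 and C10) | CC(C)[Si](C(C)C)(C(C)C)OC[C@H]1C[C@@H](OC(C)=O)[C@@H](C[C@H]2O[C@@H]2C[C@H](O[Si](CC)(CC)CC)[C@H](Br)CC)O1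
F4 | step 18 | C10 chloromethanesulfonate of 24 | CC(C)[Si](C(C)C)(C(C)C)OC[C@H]1C[C@@H](OC(C)=O)[C@@H](C[C@@H]2O[C@H]([C@H](Br)CC)C[C@H]2OS(=O)(=O)CCl)O1
F5 | step 21 | 1-(trimethylsilyl)alkynyl carbinols at C3 (both C3 epimers) | C[Si](C)(C)C#CC(O)[C@H]1C[C@@H](OC(C)=O)[C@@H](C[C@@H]2O[C@H]([C@H](Br)CC)C[C@@H]2Br)O1
F6 | step 21 | C3 (trimethylsilyl)ethynyl ketone | C[Si](C)(C)C#CC(=O)[C@H]1C[C@@H](OC(C)=O)[C@@H](C[C@@H]2O[C@H]([C@H](Br)CC)C[C@@H]2Br)O1
F7 | step 21 | (3R)-3-hydroxy-1-(trimethylsilyl)alkyne (silylated 28) | C[Si](C)(C)C#C[C@@H](O)[C@H]1C[C@@H](OC(C)=O)[C@@H](C[C@@H]2O[C@H]([C@H](Br)CC)C[C@@H]2Br)O1
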